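Start from 30.5%: by the last readings of the north run, at 90.0 min, that fraction of the first end groups charged, the limiting reagent against 1.02 equiv of second end groups, stood in neither links nor over-reaction product B. Call it the unclaimed fraction, one minus links minus over-reaction product B. The balance of first end groups puts whatever is unclaimed outside the asked share, whose denominator is one minus that fraction.

| flask | first end groups | second end groups | remark | time |
|---|---|---|---|---|
| north | 0.25 M | 1.02 equiv | run made earlier |  |
| south-east | 0.35 M | 1.02 equiv | run made earlier |  |
| south | 0.55 M | 1.02 equiv | run made earlier |  |
| spring | 0.25 M | 1.02 equiv | everything together at the start | 1.5 h |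
| noon | 0.25 M (fed, over 80 min) | 1.02 equiv | all else is in the flask from the start; the feed brings no volume worth counting | 1.5 h |
| summer | 0.25 M | 1.02 equiv (in portions, 3, over 80 min) | first portion at the start, last at 80 min | 1.5 h |
| winter | 0.25 M | 1.02 equiv (fed, over 80 min) | all else is in the flask from the start; the feed brings no volume worth counting | 1.5 h |

| run | time / min | links / % | over-reaction product B / % |
|---|---|---|---|
| north | 8.00 | 43.4 | 12.0 |
| north | 15.0 | 36.6 | 21.8 |
| north | 25.0 | 28.5 | 32.1 |
| north | 50.0 | 12.6 | 49.8 |
| north | 90.0 | 5.7 | 63.8 |
| south-east | 5.00 | 47.9 | 7.1 |
| south-east | 15.0 | 35.0 | 22.6 |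
| south-east | 25.0 | 26.0 | 36.0 |
| south-east | 40.0 | 14.9 | 46.6 |
| south-east | 50.0 | 11.4 | 52.7 |
| south | 5.00 | 48.1 | 9.8 |
| south | 15.0 | 36.0 | 23.7 |
| south | 25.0 | 25.6 | 34.9 |
| south | 40.0 | 15.8 | 47.8 |
| south | 50.0 | 11.7 | 53.0 |

(readings scatter by 1 percentage point)

- the numbers in the tables scatter with a standard deviation of 1 percentage point
- candidate steps: links -> over-reaction product A; links -> over-reaction product B; second end groups -> decomposed reagent; first end groups + second end groups <-> links + by-product

- the flask with the highest share of links in links plus over-reaction product B ("all alike" if they lie within 1.5 percentage points) (spring / noon / summer / winter / all alike)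
- share of links in links plus over-reaction product B at the end, spring
- share of links in links plus over-reaction product B at the end, noon
- share of links in links plus over-reaction product B at the end, summer
- share of links in links plus over-reaction product B at the end, winter

You take over the bench now. Spring has the north recipe, so my estimate for it rests on north's last readings, each with a scatter of 1 percentage point: links read 5.7% of the charge, which gives a share of about 8.20%. Between 15.0 min and 50.0 min, the north readings halve links in about 22.8 min, shorter than the 1.5 h run. So leave summer's last portion at 80 min: links it makes wait 10.0 min for the reading, shorter than that half-life.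

The forecast names summer, with spring 8.2%, noon 20%, summer 25% and winter 23%. Its ground for dosing: “Dosing keeps the equilibrium forward by limiting one partner”.

The flask gives summer: 24.8%, against spring 6.28%, noon 15.8% and winter 21.1%.

    links → over-reaction product A (k = 1.70 × 10⁻⁴ min⁻¹)
    links → over-reaction product B (k = 0.0380 min⁻¹)
    second end groups → decomposed reagent (k = 0.0150 min⁻¹)
    first end groups + second end groups ⇌ links + by-product (K = 1.60, k = 1.20 L mol⁻¹ min⁻¹)

Summer's lead over winter is 3.7 points, and a run has to overturn that for the call to fail; second end groups at 0.336 equiv or 1.69 equiv move summer's share by 5 points. In spring the unclaimed fraction is 32.8%, and spring's links of 4.22% over the remainder give 6.28%. In noon the unclaimed fraction is 51.5%, larger than spring's, and noon's links of 7.66% over the remainder give 15.8%.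

(The earlier runs and the new flask were generated by integration for an exercise, noise included.)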